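The route rests on disconnecting the C2–C3 bond of ring C in the ketol sense. The C3 carbinol and C4 ketone of the 3-hydroxychroman-4-one make ring C the ring-enlarged isomer of a 3-hydroxy-2-aryl-2,3-dihydrobenzofuran-3-carbaldehyde in which C2 is still bonded to the future C4. One chelation-controlled 1,2-shift of C2 from that carbinol carbon to the formyl carbon forms C2–C3, turns the furan ring into ring C, unveils the C4 ketone and sets C3 trans to ring B, while C2 is carried through unchanged. The precursor is an α-hydroxy aldehyde whose C2 centre comes from an asymmetric rhodium-carbene C–H insertion and whose quaternary C3 bears hydroxyl and formyl, the formyl cis to ring B.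

Key step: step 13

Assumption: Rh2(R-PTTL)4 is taken to deliver the (2S,3R)-cis ester needed in step 9, by analogy with the sense of induction recalled for its mirror image on simpler 2-benzyloxyphenyl diazoacetates; if this substrate responds in the opposite sense, Rh2(S-PTTL)4 is used and nothing else changes.

Step 1
Reactants: 1 3,5-dimethoxyphenol
Product: 2 (3,5-dimethoxyphenoxy)triisopropylsilane
Conditions: TIPSCl, imidazole, DMF, rt
Reagents that add atoms: triisopropylsilyl chloride, CC(C)[Si](Cl)(C(C)C)C(C)C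
Why: Silyl ether formation gives a bulky, weakly coordinating phenol ether that survives n-BuLi and keeps ring A symmetric.

Step 2
Reactants: 2 (3,5-dimethoxyphenoxy)triisopropylsilane; 3 prenyl bromide (1-bromo-3-methylbut-2-ene)
Product: 5 [3,5-dimethoxy-4-(3-methylbut-2-enyl)phenoxy]triisopropylsilane, via aryllithium 4 (not isolated)
Conditions: n-BuLi, TMEDA, THF, 0 °C to rt; then CuBr·SMe2 (20 mol%), 3, −78 to 0 °C
Reagents that add atoms: none
Why: Directed ortho-metalation should remove the C4 proton flanked by both methoxy groups, the bulky silyl ether shielding C2 and C6, and the copper-mediated SN2 allylation then joins the aryl carbon to the primary carbon of prenyl bromide.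

Step 3
Reactants: 5 [3,5-dimethoxy-4-(3-methylbut-2-enyl)phenoxy]triisopropylsilane
Product: 6 3,5-dimethoxy-4-(3-methylbut-2-enyl)phenol
Conditions: Bu4NF, THF, 0 °C
Reagents that add atoms: none
Why: Fluoride-induced desilylation of an aryl silyl ether is fast and leaves the prenyl group and the methyl ethers untouched.

Step 4
Reactants: 6 3,5-dimethoxy-4-(3-methylbut-2-enyl)phenol; 7 oxalyl chloride
Product: 9 methyl 2-[6-hydroxy-2,4-dimethoxy-3-(3-methylbut-2-enyl)phenyl]-2-oxoacetate, via benzofuran-2,3-dione 8 (not isolated)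
Conditions: 7, Et2O, 0 °C to rt, N2 sweep; then MeOH, rt
Reagents that add atoms: methanol, CO
Why: O-acylation by oxalyl chloride and intramolecular Friedel–Crafts acylation at the single kind of free ortho carbon of this symmetric phloroglucinol-type ring should give dione 8, whose activated aryl ester is opened by methanolysis, while ether as solvent and the nitrogen sweep keep HCl away from the prenyl alkene.

Step 5
Reactants: 10 isovanillin (3-hydroxy-4-methoxybenzaldehyde)
Product: 11 4-methoxy-3-(methoxymethoxy)benzaldehyde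
Conditions: MOMCl, iPr2NEt, CH2Cl2, 0 °C to rt
Reagents that add atoms: chloromethyl methyl ether, COCCl
Why: Acetal protection of the ring B phenol by O-alkylation masks it for the carbene, enolate and hydride steps and is removable with dilute acid.

Step 6
Reactants: 11 4-methoxy-3-(methoxymethoxy)benzaldehyde
Product: 12 [4-methoxy-3-(methoxymethoxy)phenyl]methanol
Conditions: NaBH4, MeOH, 0 °C
Reagents that add atoms: none
Why: Borohydride reduction of an aryl aldehyde to the benzylic alcohol is chemoselective and leaves the acetal intact.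

Step 7
Reactants: 9 methyl 2-[6-hydroxy-2,4-dimethoxy-3-(3-methylbut-2-enyl)phenyl]-2-oxoacetate; 12 [4-methoxy-3-(methoxymethoxy)phenyl]methanol
Product: 13 methyl 2-[2,4-dimethoxy-6-{[4-methoxy-3-(methoxymethoxy)phenyl]methoxy}-3-(3-methylbut-2-enyl)phenyl]-2-oxoacetate
Conditions: PPh3, DIAD, THF, 0 °C (betaine preformed); then 9 and 12, 0 °C to rt
Reagents that add atoms: none
Why: Mitsunobu etherification of the acidic hydrogen-bonded phenol with a primary benzylic alcohol installs the benzylic C–H bonds for the insertion without a labile electron-rich benzyl halide, the betaine being preformed so that free PPh3 does not meet the keto ester.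

Step 8
Reactants: 13 methyl 2-[2,4-dimethoxy-6-{[4-methoxy-3-(methoxymethoxy)phenyl]methoxy}-3-(3-methylbut-2-enyl)phenyl]-2-oxoacetate
Product: 15 methyl 2-diazo-2-[2,4-dimethoxy-6-{[4-methoxy-3-(methoxymethoxy)phenyl]methoxy}-3-(3-methylbut-2-enyl)phenyl]acetate, via tosylhydrazone 14 (not isolated)
Conditions: TsNHNH2, toluene, 80 °C; then DBU, CH2Cl2, 0 °C to rt
Reagents that add atoms: 4-methylbenzenesulfonohydrazide, Cc1ccc(cc1)S(=O)(=O)NN
Why: Condensation of the ester-activated ketone with tosylhydrazide and base-induced loss of sulfinate (Bamford–Stevens-type elimination) is the standard way from an aryl glyoxylate to an aryldiazoacetate.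

Step 9
Reactants: 15 methyl 2-diazo-2-[2,4-dimethoxy-6-{[4-methoxy-3-(methoxymethoxy)phenyl]methoxy}-3-(3-methylbut-2-enyl)phenyl]acetate
Product: 16 methyl (2S,3R)-4,6-dimethoxy-2-[4-methoxy-3-(methoxymethoxy)phenyl]-5-(3-methylbut-2-enyl)-2,3-dihydro-1-benzofuran-3-carboxylate (2,3-cis)
Conditions: Rh2(R-PTTL)4 (dirhodium tetrakis[N-phthaloyl-(R)-tert-leucinate], 1–2 mol%), toluene, −78 to −40 °C
Reagents that add atoms: none
Why: Intramolecular 1,5 C–H insertion of the donor/acceptor rhodium carbene into the benzylic C–H bond next to the ether oxygen closes the dihydrofuran ring, the chiral carboxylate ligands setting C2 and favouring the cis ester, and this doubly activated methylene should react far faster than the methyl C–H bonds of the other ortho methoxy group or the remote prenyl alkene.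

Step 10
Reactants: 16 methyl (2S,3R)-4,6-dimethoxy-2-[4-methoxy-3-(methoxymethoxy)phenyl]-5-(3-methylbut-2-enyl)-2,3-dihydro-1-benzofuran-3-carboxylate
Product: 18 methyl (2R,3S)-3-hydroxy-4,6-dimethoxy-2-[4-methoxy-3-(methoxymethoxy)phenyl]-5-(3-methylbut-2-enyl)-2,3-dihydro-1-benzofuran-3-carboxylate (3-hydroxyl trans to the aryl group), via potassium enolate 17 (not isolated)
Conditions: KN(SiMe3)2, THF, −78 °C; 2-(phenylsulfonyl)-3-phenyloxaziridine, −78 °C; AcOH quench
Reagents that add atoms: 2-(phenylsulfonyl)-3-phenyloxaziridine, O=S(=O)(c1ccccc1)N1OC1c1ccccc1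
Why: Enolate hydroxylation with an N-sulfonyloxaziridine should occur on the face opposite the C2 aryl group, so that the hydroxyl ends up trans and the ester carbon cis to ring B, while ring opening by β-elimination is blocked because the C2–O bond lies in the nodal plane of the enolate.

Step 11
Reactants: 18 methyl (2R,3S)-3-hydroxy-4,6-dimethoxy-2-[4-methoxy-3-(methoxymethoxy)phenyl]-5-(3-methylbut-2-enyl)-2,3-dihydro-1-benzofuran-3-carboxylate
Product: 19 (2R,3R)-3-(hydroxymethyl)-4,6-dimethoxy-2-[4-methoxy-3-(methoxymethoxy)phenyl]-5-(3-methylbut-2-enyl)-2,3-dihydro-1-benzofuran-3-ol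
Conditions: LiAlH4, THF, 0 °C
Reagents that add atoms: none
Why: Hydride reduction of the ester to the primary alcohol leaves the acetal, the alkene and both stereocentres untouched (the descriptor at C3 changes only through the priority rules).

Step 12
Reactants: 19 (2R,3R)-3-(hydroxymethyl)-4,6-dimethoxy-2-[4-methoxy-3-(methoxymethoxy)phenyl]-5-(3-methylbut-2-enyl)-2,3-dihydro-1-benzofuran-3-ol
Product: 20 (2R,3S)-3-hydroxy-4,6-dimethoxy-2-[4-methoxy-3-(methoxymethoxy)phenyl]-5-(3-methylbut-2-enyl)-2,3-dihydro-1-benzofuran-3-carbaldehyde (formyl cis to the aryl group)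
Conditions: SO3·pyridine, DMSO, iPr2NEt, CH2Cl2, 0 °C
Reagents that add atoms: none
Why: Parikh–Doering oxidation converts only the primary alcohol, the tertiary carbinol being inert, under non-acidic conditions at 0 °C that should cause neither dehydration nor premature rearrangement.

Step 13
Reactants: 20 (2R,3S)-3-hydroxy-4,6-dimethoxy-2-[4-methoxy-3-(methoxymethoxy)phenyl]-5-(3-methylbut-2-enyl)-2,3-dihydro-1-benzofuran-3-carbaldehyde
Product: 21 (2R,3R)-3-hydroxy-5,7-dimethoxy-2-[4-methoxy-3-(methoxymethoxy)phenyl]-6-(3-methylbut-2-enyl)-2,3-dihydro-4H-chromen-4-one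
Conditions: Al(OtBu)3 (1.2 equiv), toluene, rt to 60 °C; aq. potassium sodium tartrate work-up
Reagents that add atoms: none
Why: Proposed new method: alkoxide exchange with Al(OtBu)3 binds the C3 hydroxyl of 20 and the aluminium chelates the formyl oxygen, whereupon the C2–C3 bond migrates with retention at C2 to the activated formyl carbon while the old carbinol carbon becomes the C4 ketone (α-ketol or acyloin rearrangement), a tert-butoxide being chosen because, unlike an isopropoxide, it cannot reduce the aldehyde by Meerwein–Ponndorf–Verley hydride transfer. The closest known reaction type is the Lewis acid- or base-mediated α-ketol shift that enlarges 1-hydroxycycloalkyl aldehydes and ketones by one carbon, which has not been shown on a 3-hydroxy-2,3-dihydrobenzofuran-3-carbaldehyde. Ring C is not closed by a cyclisation but arises from this 1,2-shift, which inserts the former formyl carbon between C2 and the old carbinol carbon and so enlarges the five-membered oxygen ring to the six-membered one. The new C3 centre is controlled by the chelate together with the existing C2 centre, since with the formyl group cis to ring B and its C=O eclipsing the C3–O bond C2 adds to the carbonyl face that leaves the C3 hydrogen on the side of ring B, giving the 2,3-trans ketol, which is also the more stable epimer (equatorial hydroxyl hydrogen-bonded to the C4 carbonyl) should C3 equilibrate. The step needs migration of C2 and not of the ring A carbon C3a, which should be secured because C2 is a secondary carbon bearing the ring oxygen and a para-methoxyphenyl group and because the shift is reversible and funnels into the aryl ketone conjugated with the trioxygenated ring A. Loss of water to a benzofuran is disfavoured because ionisation at C3 would place a cation next to the formyl group, and the aprotic, weakly basic medium should also protect C2 from epimerisation.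

Step 14
Reactants: 21 (2R,3R)-3-hydroxy-5,7-dimethoxy-2-[4-methoxy-3-(methoxymethoxy)phenyl]-6-(3-methylbut-2-enyl)-2,3-dihydro-4H-chromen-4-one
Product: 22 (2R,3R)-3-hydroxy-2-(3-hydroxy-4-methoxyphenyl)-5,7-dimethoxy-6-(3-methylbut-2-enyl)-2,3-dihydro-4H-chromen-4-one
Conditions: 2 M HCl, MeOH, 40 °C
Reagents that add atoms: none
Why: Acid-catalysed acetal exchange removes the methoxymethyl group while the 5-oxygen is still methylated, so that no free hydroxyl stands next to the prenyl group during the only protic acid step and cyclisation to a chromane cannot occur.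

Step 15
Reactants: 22 (2R,3R)-3-hydroxy-2-(3-hydroxy-4-methoxyphenyl)-5,7-dimethoxy-6-(3-methylbut-2-enyl)-2,3-dihydro-4H-chromen-4-one
Product: 23 (2R,3R)-3,5-dihydroxy-2-(3-hydroxy-4-methoxyphenyl)-7-methoxy-6-(3-methylbut-2-enyl)-2,3-dihydro-4H-chromen-4-one (CNP0146895.1)
Conditions: MgI2·OEt2 (3–4 equiv), toluene/Et2O, 60 °C
Reagents that add atoms: none
Why: Chelation-controlled ether cleavage, in which magnesium held between the C4 carbonyl and the peri 5-methoxy oxygen activates only that methyl group towards iodide, should spare the 7- and 4'-methyl ethers, the prenyl group and both stereocentres.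

Compound list
1 | 3,5-dimethoxyphenol | COc1cc(O)cc(OC)c1 | starting material
2 | (3,5-dimethoxyphenoxy)triisopropylsilane | COc1cc(OC)cc(O[Si](C(C)C)(C(C)C)C(C)C)c1 | intermediate
3 | prenyl bromide (1-bromo-3-methylbut-2-ene) | CC(C)=CCBr | starting material
4 | [2,6-dimethoxy-4-(triisopropylsilyloxy)phenyl]lithium | [Li]c1c(OC)cc(O[Si](C(C)C)(C(C)C)C(C)C)cc1OC | intermediate (not isolated)
5 | [3,5-dimethoxy-4-(3-methylbut-2-enyl)phenoxy]triisopropylsilane | COc1cc(O[Si](C(C)C)(C(C)C)C(C)C)cc(OC)c1CC=C(C)C | intermediate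
6 | 3,5-dimethoxy-4-(3-methylbut-2-enyl)phenol | COc1cc(O)cc(OC)c1CC=C(C)C | intermediate
7 | oxalyl chloride | O=C(Cl)C(=O)Cl | starting material
8 | 4,6-dimethoxy-5-(3-methylbut-2-enyl)-1-benzofuran-2,3-dione | COc1cc2OC(=O)C(=O)c2c(OC)c1CC=C(C)C | intermediate (not isolated)
9 | methyl 2-[6-hydroxy-2,4-dimethoxy-3-(3-methylbut-2-enyl)phenyl]-2-oxoacetate | COC(=O)C(=O)c1c(O)cc(OC)c(CC=C(C)C)c1OC | intermediate
10 | isovanillin (3-hydroxy-4-methoxybenzaldehyde) | COc1ccc(C=O)cc1O | starting material
11 | 4-methoxy-3-(methoxymethoxy)benzaldehyde | COCOc1cc(C=O)ccc1OC | intermediate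
12 | [4-methoxy-3-(methoxymethoxy)phenyl]methanol | COCOc1cc(CO)ccc1OC | intermediate
13 | methyl 2-[2,4-dimethoxy-6-{[4-methoxy-3-(methoxymethoxy)phenyl]methoxy}-3-(3-methylbut-2-enyl)phenyl]-2-oxoacetate | COC(=O)C(=O)c1c(OCc2ccc(OC)c(OCOC)c2)cc(OC)c(CC=C(C)C)c1OC | intermediate
14 | 4-methylbenzenesulfonylhydrazone of 13 (C=N geometry not defined) | COC(=O)C(=NNS(=O)(=O)c1ccc(C)cc1)c1c(OCc2ccc(OC)c(OCOC)c2)cc(OC)c(CC=C(C)C)c1OC | intermediate (not isolated)
15 | methyl 2-diazo-2-[2,4-dimethoxy-6-{[4-methoxy-3-(methoxymethoxy)phenyl]methoxy}-3-(3-methylbut-2-enyl)phenyl]acetate | COC(=O)C(=[N+]=[N-])c1c(OCc2ccc(OC)c(OCOC)c2)cc(OC)c(CC=C(C)C)c1OC | intermediate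
16 | methyl (2S,3R)-4,6-dimethoxy-2-[4-methoxy-3-(methoxymethoxy)phenyl]-5-(3-methylbut-2-enyl)-2,3-dihydro-1-benzofuran-3-carboxylate (2,3-cis) | COc1ccc([C@H]2Oc3cc(OC)c(CC=C(C)C)c(OC)c3[C@H]2C(=O)OC)cc1OCOC | intermediate
17 | potassium ester enolate of 16 (C2 configuration as in 16, C3 planar) | COc1ccc([C@H]2Oc3cc(OC)c(CC=C(C)C)c(OC)c3C2=C([O-])OC)cc1OCOC.[K+] | intermediate (not isolated)
18 | methyl (2R,3S)-3-hydroxy-4,6-dimethoxy-2-[4-methoxy-3-(methoxymethoxy)phenyl]-5-(3-methylbut-2-enyl)-2,3-dihydro-1-benzofuran-3-carboxylate (3-OH trans to aryl) | COc1ccc([C@H]2Oc3cc(OC)c(CC=C(C)C)c(OC)c3[C@@]2(O)C(=O)OC)cc1OCOC | intermediate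
19 | (2R,3R)-3-(hydroxymethyl)-4,6-dimethoxy-2-[4-methoxy-3-(methoxymethoxy)phenyl]-5-(3-methylbut-2-enyl)-2,3-dihydro-1-benzofuran-3-ol (3-OH trans to aryl) | COc1ccc([C@H]2Oc3cc(OC)c(CC=C(C)C)c(OC)c3[C@@]2(O)CO)cc1OCOC | intermediate
20 | (2R,3S)-3-hydroxy-4,6-dimethoxy-2-[4-methoxy-3-(methoxymethoxy)phenyl]-5-(3-methylbut-2-enyl)-2,3-dihydro-1-benzofuran-3-carbaldehyde (3-OH trans, formyl cis to aryl) | COc1ccc([C@H]2Oc3cc(OC)c(CC=C(C)C)c(OC)c3[C@@]2(O)C=O)cc1OCOC | intermediate
21 | (2R,3R)-3-hydroxy-5,7-dimethoxy-2-[4-methoxy-3-(methoxymethoxy)phenyl]-6-(3-methylbut-2-enyl)-2,3-dihydro-4H-chromen-4-one (2,3-trans) | COc1ccc([C@H]2Oc3cc(OC)c(CC=C(C)C)c(OC)c3C(=O)[C@@H]2O)cc1OCOC | intermediate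
22 | (2R,3R)-3-hydroxy-2-(3-hydroxy-4-methoxyphenyl)-5,7-dimethoxy-6-(3-methylbut-2-enyl)-2,3-dihydro-4H-chromen-4-one | COc1ccc([C@H]2Oc3cc(OC)c(CC=C(C)C)c(OC)c3C(=O)[C@@H]2O)cc1O | intermediate
23 | (2R,3R)-3,5-dihydroxy-2-(3-hydroxy-4-methoxyphenyl)-7-methoxy-6-(3-methylbut-2-enyl)-2,3-dihydro-4H-chromen-4-one | COc1ccc([C@H]2Oc3cc(OC)c(CC=C(C)C)c(O)c3C(=O)[C@@H]2O)cc1O | target

Total step count: 15.
Longest linear sequence: 13 steps (steps 1–4 and 7–15, from 3,5-dimethoxyphenol); the ring B branch (steps 5 and 6) joins at step 7.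

Steps most likely to fail

1. Step 13 (proposed new method). The shift may take the wrong course: migration of the ring A carbon instead of C2, loss of water with aromatisation of the furan ring, or hydride transfer between aluminium alkoxides. The fallback uses the known chalcone epoxide route; it sets out from phenol 6 and aldehyde 11 and comes back at 22. Phenol 6 is protected with MOMCl and iPr2NEt as 1,3-dimethoxy-5-(methoxymethoxy)-2-(3-methylbut-2-enyl)benzene F1. Ortho-lithiation with n-BuLi and TMEDA between the acetal and a methoxy group, followed by N-methoxy-N-methylacetamide, gives 1-[2,4-dimethoxy-6-(methoxymethoxy)-3-(3-methylbut-2-enyl)phenyl]ethanone F2. Claisen–Schmidt condensation with 11 (KOH, EtOH) gives (2E)-1-[2,4-dimethoxy-6-(methoxymethoxy)-3-(3-methylbut-2-enyl)phenyl]-3-[4-methoxy-3-(methoxymethoxy)phenyl]prop-2-en-1-one F3. Juliá–Colonna epoxidation (poly-L-leucine, urea–H2O2, DBU, THF) is nucleophilic and should not touch the prenyl alkene; it should give [2,4-dimethoxy-6-(methoxymethoxy)-3-(3-methylbut-2-enyl)phenyl]{(2R,3S)-3-[4-methoxy-3-(methoxymethoxy)phenyl]oxiran-2-yl}methanone F4. HCl in MeOH then removes both acetals, and the freed 2'-hydroxyl opens the epoxide at the benzylic carbon with inversion, which should give the trans ketol 22.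

2. Step 9. The carbene carbon is flanked by two ortho substituents, so the insertion may be slow, poorly enantioselective, or diverted into a methoxy C–H bond. The fallback replaces catalyst control by resolution; it sets out from 15 and comes back at 18. Decomposition of 15 with achiral Rh2(OAc)4 and equilibration with NaOMe in MeOH should give racemic trans methyl 4,6-dimethoxy-2-[4-methoxy-3-(methoxymethoxy)phenyl]-5-(3-methylbut-2-enyl)-2,3-dihydro-1-benzofuran-3-carboxylate F5. Preparative chromatography on a chiral stationary phase delivers the (2S,3S)-trans ester F6, which under the conditions of step 10 forms the same enolate 17 and hence 18.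

3. Step 4. Liberated HCl may add to the prenyl double bond, or the aryl oxalyl chloride may not close to the dione. The fallback forms the C–C bond without acid; it sets out from 6 and comes back at 9. The bromomagnesium phenoxide of 6 (EtMgBr, then CH2Cl2) is hydroxyalkylated at the ortho carbon by methyl glyoxylate through a chelated transition state, giving methyl 2-hydroxy-2-[6-hydroxy-2,4-dimethoxy-3-(3-methylbut-2-enyl)phenyl]acetate F7. Oxidation of the benzylic alcohol with MnO2 in CH2Cl2 gives 9.

Further compounds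
F1 | step 13 | 1,3-dimethoxy-5-(methoxymethoxy)-2-(3-methylbut-2-enyl)benzene | COCOc1cc(OC)c(CC=C(C)C)c(OC)c1
F2 | step 13 | 1-[2,4-dimethoxy-6-(methoxymethoxy)-3-(3-methylbut-2-enyl)phenyl]ethanone | CC(=O)c1c(OCOC)cc(OC)c(CC=C(C)C)c1OC
F3 | step 13 | (2E)-1-[2,4-dimethoxy-6-(methoxymethoxy)-3-(3-methylbut-2-enyl)phenyl]-3-[4-methoxy-3-(methoxymethoxy)phenyl]prop-2-en-1-one | COCOc1cc(/C=C/C(=O)c2c(OCOC)cc(OC)c(CC=C(C)C)c2OC)ccc1OC
F4 | step 13 | [2,4-dimethoxy-6-(methoxymethoxy)-3-(3-methylbut-2-enyl)phenyl]{(2R,3S)-3-[4-methoxy-3-(methoxymethoxy)phenyl]oxiran-2-yl}methanone | O=C(c1c(OCOC)cc(OC)c(CC=C(C)C)c1OC)[C@@H]1O[C@H]1c1ccc(OC)c(OCOC)c1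
F5 | step 9 | racemic trans methyl 4,6-dimethoxy-2-[4-methoxy-3-(methoxymethoxy)phenyl]-5-(3-methylbut-2-enyl)-2,3-dihydro-1-benzofuran-3-carboxylate (both enantiomers) | COc1ccc([C@H]2Oc3cc(OC)c(CC=C(C)C)c(OC)c3[C@@H]2C(=O)OC)cc1OCOC.COc1ccc([C@@H]2Oc3cc(OC)c(CC=C(C)C)c(OC)c3[C@H]2C(=O)OC)cc1OCOC
F6 | step 9 | methyl (2S,3S)-4,6-dimethoxy-2-[4-methoxy-3-(methoxymethoxy)phenyl]-5-(3-methylbut-2-enyl)-2,3-dihydro-1-benzofuran-3-carboxylate (2,3-trans) | COc1ccc([C@H]2Oc3cc(OC)c(CC=C(C)C)c(OC)c3[C@@H]2C(=O)OC)cc1OCOC
F7 | step 4 | methyl 2-hydroxy-2-[6-hydroxy-2,4-dimethoxy-3-(3-methylbut-2-enyl)phenyl]acetate (racemic) | COC(=O)C(O)c1c(O)cc(OC)c(CC=C(C)C)c1OC
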